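**Assumptions (one line each):**
- The target is the natural ent-kaurane-series 6,7-seco spirolactone, with the absolute configuration encoded in the given SMILES.
- The A-ring fragment is made racemic. The enantiopure bicyclic acid 7 resolves it when the two diastereomeric esters are separated at Step 14 (theoretical maximum 50% for that branch).
- The C6 methyl-acetal anomer is separated after acetalisation.

## Retrosynthetic overview
1. Target 27 ⇐ C15 allylic oxidation ⇐ C6 methyl acetal 25 ⇐ C6 γ-lactone → lactol reduction ⇐ C12-deoxygenated spiro-dilactone 23 ⇐ 21.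
2. Ketone 21 ⇐ photoredox deoxygenative 6-exo radical cyclisation (new) of tertiary oxalate 20 onto a bridged enone. This forms the C9–C10 bond, the spiro-δ-lactone and the C10 quaternary centre, with the ester tether linking acid 7 and diol 17.
3. Enone acid 7 ⇐ bicyclo[3.2.1]octanone 5, built by an enantioselective desymmetrising Pd α-alkenylation (new) of 4. Commercial ketal ester 1 and 2,3-dibromopropene give 4. Diol 17 ⇐ Diels–Alder of citraconic anhydride with a dienol ether, then regioselective anhydride reduction (C6/C19 γ-lactone) and enoate → epoxide → SmI2 to install the C10 tertiary alcohol.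
4. Ring-formation order: C/D bicycle (Step 3) → A ring (Step 7) → spiro δ-lactone (Step 17) → C6/C19 THF acetal (Steps 20–21) → C15 enone last.

## Route

**Step 1**
Reactants: 1 methyl 1,4-dioxaspiro[4.5]decane-8-carboxylate; 2 2,3-dibromopropene
Product: 3 methyl 8-(2-bromoallyl)-1,4-dioxaspiro[4.5]decane-8-carboxylate
Conditions: LDA, THF, –78 °C; then 2, –78 → 0 °C
Reagents that add atoms: 2,3-dibromopropene, C=C(Br)CBr
Why: Ester-enolate SN2 alkylation at the more reactive allylic bromide builds the C8 quaternary carbon, and the vinyl bromide survives.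

**Step 2**
Reactants: 3
Product: 4 methyl 1-(2-bromoallyl)-4-oxocyclohexane-1-carboxylate (achiral, prochiral)
Conditions: 2 M HCl (aq), acetone, 50 °C
Reagents that add atoms: water, O
Why: Acid hydrolysis of the ketal unmasks the C12 ketone and leaves the ester and vinyl bromide intact.

**Step 3**
Reactants: 4
Product: 5 methyl (1R,5R)-7-methylidene-2-oxobicyclo[3.2.1]octane-5-carboxylate
Conditions: Pd2(dba)3 (2.5 mol%), (R)-DTBM-SEGPHOS (6 mol%), NaOtBu, toluene, 80 °C
Reagents that add atoms: none
Why: Proposed new method: the chiral Pd–bisphosphine adds oxidatively into the vinyl bromide and selects one of the two enantiotopic α-carbons of the ketone (C11 vs C13) to bind as the enolate. C(sp2)–C(sp3) reductive elimination then forms the C13–C16 bond, giving the bridged bicycle with the exocyclic methylene and setting C8 and C13 together. The closest known reactions are racemic intramolecular ketone α-alkenylation and enantioselective desymmetrising α-arylation. Use (S)-ligand if the opposite enantiomer forms.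

**Step 4**
Reactants: 5
Product: 6 (1R,5R)-7-methylidene-2-oxobicyclo[3.2.1]octane-5-carboxylic acid
Conditions: KOSiMe3, THF, 60 °C; then 1 M HCl
Reagents that add atoms: none
Why: Anhydrous silanolate cleavage is suited to a very hindered bridgehead methyl ester and leaves the ketone and alkene untouched, with no stereocentre affected.

**Step 5**
Reactants: 6
Product: 7 (1R,5R)-7-methylidene-2-oxobicyclo[3.2.1]oct-3-ene-5-carboxylic acid
Conditions: IBX, 4-methoxypyridine N-oxide, DMSO, 65 °C
Reagents that add atoms: none
Why: Ketone dehydrogenation can only go toward C11, because C13 is a bridgehead, so the C11=C9 enone forms regiospecifically.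

**Step 6**
Reactants: 8 (2E)-penta-2,4-dien-1-ol
Product: 9 tert-butyl(dimethyl){[(2E)-penta-2,4-dien-1-yl]oxy}silane
Conditions: TBSCl, imidazole, DMF, 0 → 23 °C
Reagents that add atoms: TBSCl, CC(C)(C)[Si](C)(C)Cl
Why: Silyl protection of the primary alcohol (C20 oxygen).

**Step 7**
Reactants: 9; 10 citraconic anhydride
Product: 11 (±)-7-[(TBSO)methyl]-3a-methyl-3a,4,7,7a-tetrahydroisobenzofuran-1,3-dione (cis-anhydride; racemic, drawn as the series leading to target)
Conditions: neat or toluene, 80 °C, 24 h
Reagents that add atoms: none beyond the numbered reactants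
Why: Diels–Alder with suprafacial cis addition fixes the C4/C5 relative configuration. The regiochemistry with the substituted diene terminus bonded to the unsubstituted CH of the dienophile is assumed on steric grounds, and the minor regioisomer is removed chromatographically.

**Step 8**
Reactants: 11
Product: 12 (±)-saturated anhydride
Conditions: H2 (1 atm), 10% Pd/C, EtOAc, 23 °C, 1 h
Reagents that add atoms: none
Why: Hydrogenation of the unactivated ring alkene, with the non-allylic silyl ether and anhydride intact.

**Step 9**
Reactants: 12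
Product: 13 (±)-7-[(TBSO)methyl]-3a-methylhexahydroisobenzofuran-1(3H)-one (cis-fused 6,19-γ-lactone)
Conditions: NaBH4, THF, 0 → 23 °C; then 1 M HCl
Reagents that add atoms: none
Why: Hydride attacks the more hindered carbonyl (C19, next to quaternary C4) of the unsymmetrical anhydride. The remaining carbonyl is then C6, giving the 6,19-lactone that sets the C6 oxidation level and the C19/C18 differentiation.

**Step 10**
Reactants: 13
Product: 14 (±)-7-[(TBSO)methyl]-3a-methyl-3a,4,5,6-tetrahydroisobenzofuran-1(3H)-one (C5=C10 enoate)
Conditions: LDA, THF, –78 °C; PhSeBr; then 30% H2O2, pyridine, CH2Cl2, 0 °C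
Reagents that add atoms: none (PhSe is lost)
Why: α-Selenation and selenoxide syn-elimination use the only β-hydrogen, at C10. This erases the C10 and C5 stereocentres and leaves an α-alkylidene lactone.

**Step 11**
Reactants: 14
Product: 15 (±)-C5–C10 epoxy lactone (C4 centre retained; epoxide stereochemistry unspecified)
Conditions: t-BuOOH, DBU, THF, 0 °C
Reagents that add atoms: tert-butyl hydroperoxide, CC(C)(C)OO (delivers O)
Why: Nucleophilic (Weitz–Scheffer) epoxidation of the electron-poor tetrasubstituted enoate gives the oxygen at C10 as required.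

**Step 12**
Reactants: 15
Product: 16 (±)-β-hydroxy lactone (C10 tertiary alcohol, C20 OTBS)
Conditions: SmI2, MeOH, THF, 0 °C
Reagents that add atoms: none
Why: Reductive C5–O cleavage of the α,β-epoxy lactone gives the β-hydroxy lactone. The Sm enolate is protonated to the cis-fused 6,19-lactone, which fixes C5 relative to C4.

**Step 13**
Reactants: 16
Product: 17 (±)-7-hydroxy-7-(hydroxymethyl)-3a-methylhexahydroisobenzofuran-1(3H)-one
Conditions: HF·pyridine, THF/pyridine, 0 → 23 °C
Reagents that add atoms: none
Why: Buffered acidic desilylation avoids base-mediated retro-oxa-Michael elimination or translactonisation of the β-hydroxy lactone.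

**Step 14**
Reactants: 7; 17
Product: 18 (single diastereomer) primary C20 ester of 7 with 17, tertiary C10–OH free
Conditions: (i) 7, Me2C=C(Cl)NMe2, CH2Cl2, 0 → 23 °C; (ii) 17, pyridine, DMAP, CH2Cl2, 40 °C; separate diastereomers by SiO2/HPLC and keep the diastereomer that carries the target C4/C5 configuration
Reagents that add atoms: none beyond the numbered reactants
Why: The acid chloride acylates the primary alcohol selectively over the tertiary one. The enantiopure bicyclic acid turns the racemic A-fragment into separable diastereomers (resolution).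

**Step 15**
Reactants: 18
Product: 19 methyl oxalate of the C10 tertiary alcohol
Conditions: ClC(O)CO2Me, Et3N, DMAP, CH2Cl2, 0 °C
Reagents that add atoms: methyl chlorooxoacetate, COC(=O)C(=O)Cl
Why: Acylation of the tertiary alcohol makes a radical precursor, and no stereocentre is affected.

**Step 16**
Reactants: 19
Product: 20 cesium oxalate salt
Conditions: CsOH·H2O (1.0 equiv), MeOH/THF, 0 °C
Reagents that add atoms: cesium hydroxide, [Cs+].[OH-]
Why: Selective saponification of the activated oxalate methyl ester gives the photoactive cesium oxalate, and the hindered lactones survive at 0 °C.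

**Step 17**
Reactants: 20
Product: 21 C12-keto spiro-dilactone with C9–C10 bond formed
Conditions: [Ir{dF(CF3)ppy}2(dtbbpy)]PF6 (2 mol%), DMF (0.02 M), blue LEDs, 25 °C, 16 h
Reagents that add atoms: none (2 CO2 and Cs+ are lost; H+ comes from the medium)
Why: Proposed new method: excited Ir(III) oxidises the oxalate, which loses 2 CO2 to give the tertiary C10 radical. This nucleophilic radical adds 6-exo through the C7 ester tether to the β-carbon C9 of the enone. The tether on C7 holds the radical on the exo face, anti to the C15–C16 bridge, so C9 is set. On ring A the attack occurs anti to the axial C19 of the cis-fused lactone, which places C20 axial and sets C10. The α-keto radical is reduced by Ir(II) and protonated at C11. The closest known reaction is intermolecular photoredox oxalate–Michael-acceptor coupling to quaternary centres, and the new features are the ester-tethered intramolecular version and the vicinal quaternary–tertiary bond next to a bridgehead quaternary carbon.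

**Step 18**
Reactants: 21
Product: 22 C12 tosylhydrazone
Conditions: TsNHNH2, MeOH, TsOH (cat.), 50 °C
Reagents that add atoms: p-toluenesulfonyl hydrazide, Cc1ccc(cc1)S(=O)(=O)NN
Why: Standard hydrazone condensation at the only ketone.

**Step 19**
Reactants: 22
Product: 23 C12-deoxy spiro-dilactone
Conditions: catecholborane, CHCl3, 0 → 23 °C; then NaOAc·3H2O, 50 °C
Reagents that add atoms: none
Why: Hydride reduction of the tosylhydrazone with N2 loss (Kabalka-type) removes the C12 oxygen, leaving the lactones and the exocyclic alkene (fast at low temperature).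

**Step 20**
Reactants: 23
Product: 24 C6 lactol (anomeric mixture)
Conditions: DIBAL-H (1.1 equiv), CH2Cl2, –78 °C; Rochelle salt work-up
Reagents that add atoms: none
Why: The more electrophilic, strained cis-fused γ-lactone is reduced in preference to the δ-lactone whose carbonyl sits on the quaternary C8.

**Step 21**
Reactants: 24
Product: 25 C6 methyl acetal (15-deoxo target)
Conditions: MeOH, PPTS, 23 °C; separate C6 anomers and recycle the unwanted one by re-equilibration
Reagents that add atoms: methanol, CO
Why: Acid-catalysed cyclic methyl acetalisation through the oxocarbenium; the C6 configuration is set by separation of anomers.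

**Step 22**
Reactants: 25
Product: 26 C15 allylic alcohol (C15 epimers possible, irrelevant)
Conditions: SeO2 (0.3 equiv), TBHP, CH2Cl2, 23 °C
Reagents that add atoms: selenium dioxide, O=[Se]=O; tert-butyl hydroperoxide, CC(C)(C)OO (oxygen source)
Why: The SeO2 ene reaction followed by [2,3]-shift can only hydroxylate C15, because C13 is a bridgehead, and it leaves the acetal and lactones untouched.

**Step 23**
Reactants: 26
Product: 27 Ludongunin J
Conditions: Dess–Martin periodinane, NaHCO3, CH2Cl2, 23 °C
Reagents that add atoms: none
Why: Mild oxidation of the allylic alcohol gives the exocyclic enone (C15 ketone, C16=C17) and removes the C15 stereocentre.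

## Compound list
1 | methyl 1,4-dioxaspiro[4.5]decane-8-carboxylate | COC(=O)C1CCC2(CC1)OCCO2 | starting material
2 | 2,3-dibromopropene | C=C(Br)CBr | starting material
3 | methyl 8-(2-bromoallyl)-1,4-dioxaspiro[4.5]decane-8-carboxylate | COC(=O)C1(CC(Br)=C)CCC2(CC1)OCCO2 | intermediate
4 | methyl 1-(2-bromoallyl)-4-oxocyclohexane-1-carboxylate | COC(=O)C1(CC(Br)=C)CCC(=O)CC1 | intermediate
5 | methyl (1R,5R)-7-methylidene-2-oxobicyclo[3.2.1]octane-5-carboxylate | COC(=O)[C@]12CCC(=O)[C@H](C1)C(=C)C2 | intermediate
6 | (1R,5R)-7-methylidene-2-oxobicyclo[3.2.1]octane-5-carboxylic acid | OC(=O)[C@]12CCC(=O)[C@H](C1)C(=C)C2 | intermediate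
7 | (1R,5R)-7-methylidene-2-oxobicyclo[3.2.1]oct-3-ene-5-carboxylic acid | OC(=O)[C@]12C=CC(=O)[C@H](C1)C(=C)C2 | intermediate
8 | (2E)-penta-2,4-dien-1-ol | C=C/C=C/CO | starting material
9 | TBS ether of 8 | C=C/C=C/CO[Si](C)(C)C(C)(C)C | intermediate
10 | citraconic anhydride (3-methylfuran-2,5-dione) | CC1=CC(=O)OC1=O | starting material
11 | (±) Diels–Alder cis-anhydride, C10 carrying CH2OTBS | C[C@@]12CC=C[C@H](CO[Si](C)(C)C(C)(C)C)[C@@H]1C(=O)OC2=O | intermediate
12 | (±) saturated anhydride | C[C@@]12CCC[C@H](CO[Si](C)(C)C(C)(C)C)[C@@H]1C(=O)OC2=O | intermediate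
13 | (±) cis-fused 6,19-γ-lactone, CH2OTBS | C[C@@]12CCC[C@H](CO[Si](C)(C)C(C)(C)C)[C@@H]1C(=O)OC2 | intermediate
14 | (±) C5=C10 enoate lactone | C[C@@]12CCCC(CO[Si](C)(C)C(C)(C)C)=C1C(=O)OC2 | intermediate
15 | (±) C5–C10 epoxy lactone | C[C@@]12CCCC3(CO[Si](C)(C)C(C)(C)C)OC31C(=O)OC2 | intermediate
16 | (±) β-hydroxy lactone, C20 OTBS | C[C@@]12CCCC(O)(CO[Si](C)(C)C(C)(C)C)[C@@H]1C(=O)OC2 | intermediate
17 | (±) diol | C[C@@]12CCCC(O)(CO)[C@@H]1C(=O)OC2 | intermediate
18 | C20 ester of 7 with 17 (single diastereomer) | C[C@@]12CCCC(O)(COC(=O)[C@]34C=CC(=O)[C@H](C3)C(=C)C4)[C@@H]1C(=O)OC2 | intermediate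
19 | tertiary methyl oxalate | C[C@@]12CCCC(OC(=O)C(=O)OC)(COC(=O)[C@]34C=CC(=O)[C@H](C3)C(=C)C4)[C@@H]1C(=O)OC2 | intermediate
20 | tertiary cesium oxalate | C[C@@]12CCCC(OC(=O)C(=O)[O-])(COC(=O)[C@]34C=CC(=O)[C@H](C3)C(=C)C4)[C@@H]1C(=O)OC2.[Cs+] | intermediate
21 | C12-keto spiro-dilactone | C=C1C[C@]23C[C@H]1C(=O)C[C@H]2[C@@]1(CCC[C@@]2(C)COC(=O)[C@H]21)COC3=O | intermediate
22 | tosylhydrazone of 21 | C=C1C[C@]23C[C@H]1C(=NNS(=O)(=O)c4ccc(C)cc4)C[C@H]2[C@@]1(CCC[C@@]2(C)COC(=O)[C@H]21)COC3=O | intermediate
23 | C12-deoxy spiro-dilactone | C=C1C[C@]23C[C@H]1CC[C@H]2[C@@]1(CCC[C@@]2(C)COC(=O)[C@H]21)COC3=O | intermediate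
24 | C6 lactol (anomeric mixture, C6 unspecified) | C=C1C[C@]23C[C@H]1CC[C@H]2[C@@]1(CCC[C@@]2(C)COC(O)[C@H]21)COC3=O | intermediate
25 | 15-deoxo methyl acetal | C=C1C[C@]23C[C@H]1CC[C@H]2[C@@]1(CCC[C@@]2(C)CO[C@@H](OC)[C@H]21)COC3=O | intermediate
26 | C15 allylic alcohol (C15 unspecified) | C=C1C(O)[C@]23C[C@H]1CC[C@H]2[C@@]1(CCC[C@@]2(C)CO[C@@H](OC)[C@H]21)COC3=O | intermediate
27 | Ludongunin J | C=C1C(=O)[C@]23C[C@H]1CC[C@H]2[C@@]1(CCC[C@@]2(C)CO[C@@H](OC)[C@H]21)COC3=O | target

## Totals and risks
Total steps: 23. Longest linear sequence: 18 (Steps 6–13, then 14–23). The bicyclic-acid branch (Steps 1–5) is 5 steps.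

Three steps most likely to fail:
1. **Step 17 (photoredox radical cyclisation, new).**
   - Risks: the ester tether may resist the 6-exo geometry, the wrong C10 epimer may form, or β-acyloxy elimination may consume the oxalate.
   - Fallback: change the tether from ester to ether. Link the C7 alcohol (from BH3 reduction of 7) to the C20 oxygen of 17, run a xanthate/(TMS)3SiH 6-exo Giese cyclisation, and oxidise the cyclic ether to the δ-lactone with RuO4.
2. **Step 3 (Pd desymmetrising α-alkenylation, new).**
   - Risks: low ee, or competing enolisation at the ester.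
   - Fallback: use an achiral-ligand Pd α-alkenylation (known) to give racemic 5, then resolve acid 6 as its (S)-1-phenylethylammonium salt.
3. **Step 20 (DIBAL discrimination of the two lactones).**
   - Risk: over-reduction of the C7 δ-lactone.
   - Fallback: move the C6 reduction and acetalisation to the A-fragment at stage 16, where only one lactone exists. Carry the cis-fused THF methyl acetal through the esterification and radical steps, and separate the C6 anomers there.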